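Remark on the chemistry: compounds **23** (metathesis precursor) and **24** (metathesis product) are kept unchanged; the design change around them is that the ring C acid is carried as its bis(4‑methoxybenzyl) ether, so that one acid treatment ends the synthesis.

## Structural features

The target is an ester of two terpenoid halves. The left half is a cis‑fused 2‑benzoxepin‑1‑one: cyclohexane ring A (numbered here C‑1 to C‑6, C‑1 carrying the isopropyl group) is fused through C‑5 and C‑6 to the seven‑membered lactone ring B, C‑5–C(=O)–O–CH2–C(CO2H)=CH–C‑6. Ring A holds four stereocentres: C‑1, then the contiguous set C‑6, C‑5 and C‑4, the last a tertiary carbinol that also carries the CH2O group through which the right half is attached; the C‑5 carbonyl, the C‑6 CH= and the C‑4 hydroxyl lie on one face, the isopropyl group and the C‑4 CH2O arm on the other. The right half is an (E)‑2‑(hydroxymethyl)acrylic acid whose β‑carbon sits on C‑1' of cyclohexene ring C, cis to the isopropyl group on C‑6'; C‑1' is doubly allylic. Fragile points are C‑5 (α to the lactone carbonyl), the β‑hydroxy ester (retro‑aldol), the allylic C–O bond of ring B (with the conjugated carboxyl it forms a 2‑(acyloxymethyl)acrylate open to SN2' attack), the primary allylic alcohols and C‑1'. The real difficulty is therefore ring B: a medium ring whose ester and electrophilic acrylate unit tolerate neither strong base nor nucleophiles, attached to a ring with a quaternary carbinol beside an epimerisable centre. The key step exploits the only C=C bond of ring B, the trisubstituted bond between the carboxyl‑bearing carbon and the CH on C‑6: it can be made last, under neutral conditions, from a vinyl group on C‑6 and the C=CH2 of a 2‑(acyloxymethyl)acrylate ester on C‑5, because these two arms are cis on ring A. The SMILES strings of 23 and 24 encode the same configuration at C‑1, C‑4, C‑5 and C‑6 as 47, so no structure needed correction.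

## Logic of the disconnections

47 ⇒ 46. Only protecting‑group bonds are cut: the O–C(CH3)3 bond of the ring B ester and the two O–CH2Ar bonds on the ring C hydroxyls. All three are acid‑labile, so a single operation replaces separate fluoride and acid steps. The forward step must spare the tertiary carbinol, the allylic alcohols and the allylic lactone C–O bond.

46 ⇒ 25 + 44. The acyl C–O bond between the C‑4 CH2O group and the acrylic carbonyl is cut. This divides the molecule into two halves of similar size, each with its own stereochemical problem. The forward step must acylate the primary hydroxyl of a 1,2‑diol beside a tertiary one without moving the double bonds of 44.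

25 ⇒ 24. The O–CH2Ar bond on the C‑4 arm is restored. The primary hydroxyl then stays masked through the metathesis and everything before it. The forward step is an oxidative unmasking next to a free tertiary hydroxyl.

24 ⇒ 23. The ring B C=C bond between the acrylate α‑carbon and the CH on C‑6 is cut. It is the one bond of ring B whose formation needs neither base nor nucleophile, which matters beside an epimerisable C‑5 and an electrophilic allylic ester. The bicyclic lactone becomes a monocyclic cyclohexane with a vinyl group and an ester side arm. The forward step needs cis arms, dilution and a catalyst that is not destroyed by acrylates; the tertiary hydroxyl is left free, which costs no steps and is tolerated.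

23 ⇒ 21 + 22. The alkyl C–O bond of the side‑arm ester is cut. The acrylate unit then comes from a commercial allylic bromide and is attached under conditions too mild to touch C‑5. The forward step needs a carboxylate nucleophile only.

21 ⇒ 19 ⇒ 18. The C‑5 carboxyl is traced to a CH2O–Si group (oxidation level and O–Si bond). A silyl ether survives all earlier steps and differs from the PMB ether on the C‑4 arm. The forward oxidation must pass through a β‑hydroxy aldehyde without retro‑aldol or epimerisation.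

18 ⇒ 16 ⇒ 15 ⇒ 14 ⇒ 13. The vinyl CH=CH2 bond is traced to a lactol carbon, and the tertiary C‑4–O bond to the lactone oxygen of an iodolactone. The C‑4 stereocentre is thus set intramolecularly from the C‑6 carboxyl, and the same carbon later becomes the vinyl group. The forward sequence needs a trisubstituted alkene at C‑3=C‑4 that already carries the CH2OPMB group.

13 ⇒ 11 ⇒ 6 + 10. The ring bonds C‑5–C‑6 and C‑1–C‑2 are cut (Diels–Alder). Three stereocentres (C‑1, C‑5, C‑6) and the ring arise in one step from an achiral diene and an auxiliary‑bearing dienophile. The forward step must deliver the regiochemistry in which the acyl‑bearing carbon bonds to the substituted diene terminus.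

6 ⇒ 5 ⇒ 4 ⇒ 3 ⇒ 2 ⇒ 1, and 10 ⇒ 7 + 8. The diene is cut at its C‑3–vinyl bond (cis addition of a vinyl nucleophile to an alkynoate) and at the alkyne–carboxyl bond; the imide at its N–acyl bond. All pieces are then commercial. The forward carbometalation must give the geometry with the oxygenated terminus trans to the vinyl group.

44 ⇒ 43 ⇒ 40 + 41 + 27. The Cα=Cβ bond of the acrylate and the CH2–O bond of its side arm are cut. The whole side chain then comes in one operation from an aldehyde on C‑1'. The forward olefination must be (E)‑selective and must not epimerise the β,γ‑unsaturated aldehyde.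

40 ⇒ 39 ⇒ 38 ⇒ 37 ⇒ 36 ⇒ 35 ⇒ 33. The isopropyl group is traced through isopropenyl and acetyl to an acyl group, and the C‑1' aldehyde to a silyl‑protected CH2OH. The ring C substituent pattern then matches a Diels–Alder adduct. The forward steps must avoid base at the ketone stage, where C‑6' is epimerisable.

33 ⇒ 30 + 32; 30 ⇒ 28 + 29; 28 ⇒ 26 + 27; 32 ⇒ 31. The ring C bonds C‑1'–C‑6' and C‑4'–C‑5' are cut (Diels–Alder), then the diene at its central sp2–sp2 bond (cross‑coupling). The cis relationship and the absolute configuration of ring C come from one cycloaddition. The forward step relies on endo addition to a chelated imide.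

## Other disconnections considered

Alternative 1: The cut removes both exocyclic C–C bonds at the ring fusion of ring A (C‑5–carbonyl and C‑6–CH=) at once, leaving a cyclohexene. In the forward key step dichloroketene A2 adds in a [2+2] sense across the C‑5=C‑6 bond of the cis silyl ether A1 to give the cis‑fused dichlorocyclobutanone A3. Alkoxide ring opening would later turn the four‑membered ring into a C‑5 ester and a C‑6 dichloromethyl group, the latent aldehyde and vinyl group.
- In favour: both ring‑fusion bonds and both ring‑fusion stereocentres arise in one suprafacial step, cis by mechanism. Isopropyl and silyloxy shield the same face, so the new ring should form trans to isopropyl, and no auxiliary is needed if A1 is enantiopure.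
- Against: the orientation of the ketene on an unsymmetrical 1,2‑disubstituted alkene rests on a modest polar bias from the allylic silyloxy group. A3 also has no carbon branch at C‑4, so C‑4 must later pass through a ketone and be turned into the tertiary carbinol beside the ester‑bearing C‑5. That is a β‑keto ester stage at which C‑5 can epimerise and the ketone can enolise.
- Comparison: the cycloaddition is as stereospecific as the Diels–Alder reaction of the chosen plan. In bonds formed per step at the ring fusion, and probably in early step count, it is the better of the two. On structure it is weaker: the chosen plan fixes C‑4 intramolecularly by iodolactonisation, and Alternative 1 still needs a separate lactone closure such as the metathesis. Overall step economy is about equal.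

Alternative 2: The cut is at the ring C bonds C‑1'–C‑6' and C‑4'–C‑5'. In the forward key step the 1,3‑disubstituted diene A4 and the acryloyl imide A5 combine under Et2AlCl to give the cis cycloadduct A6: endo addition to the chelated s‑cis imide, on the face away from the benzyl group.
- In favour: the 1‑substituent (ortho) and the 3‑substituent (para) of A4 direct the same regiochemistry. Here the alternative is better than the ring A cycloaddition of the chosen plan, whose diene has opposing directors.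
- Against: the acyl group must still be converted into isopropyl over four steps through an epimerisable methyl ketone. The step also solves only the simpler half of the molecule; the four ring A stereocentres and the sensitive lactone remain.
- Comparison: this is the same cycloaddition that the chosen plan uses as supporting step 21 (A4, A5 and A6 are compounds 30, 32 and 33), so on ring C the two plans are equal in structure, mechanism and step count. As the strategic centre it would leave the closure of ring B undefined, which the metathesis provides.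

Alternative 3: The cut is the C‑5–C‑6 bond of ring A, the bond between the two ring‑fusion carbons, back to the δ‑lactone A7. In the forward key step A7 is converted (amide base, Me3SiCl) into the bis‑silyl derivative A8, a silyl ketene acetal that also carries the silylated tertiary alkoxide. Its Ireland–Claisen rearrangement, through the boat transition state enforced by the lactone ring, gives after hydrolysis the cyclohexene acid A9 with the C‑5 carboxyl and the C‑6 CH2OPMB arm cis to each other and to the C‑4 hydroxyl.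
- In favour: the carboxyl arrives at the correct oxidation level straight from the lactone carbonyl. This is better than the chosen plan, which needs steps 13 and 14 to adjust it. The C‑4 carbinol serves as the controlling element, and no auxiliary is needed at the ring‑forming step.
- Against: A7 needs two stereocentres and an (E)‑trisubstituted alkenyl group from acyclic chemistry. The lactone enolate can lose the β‑silyloxy group by elimination. A9 leaves C‑1 as an alkene carbon, so the isopropyl stereocentre must be set later by a face‑selective (hydroxyl‑directed) hydrogenation before any vinyl group is present.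
- Comparison: mechanistically the rearrangement gives the same cis C‑5/C‑6 relationship as the Diels–Alder reaction, which is a point of equality. The chosen plan sets C‑1 in the same step as C‑5 and C‑6 and needs no extra stereochemical event. Step economy is about equal, and ring B still has to be closed afterwards.

Key step: step 16

## Steps

Step 1
Reactants: 1 prop-2-yn-1-ol
Product: 2 1-methoxy-4-[(prop-2-yn-1-yloxy)methyl]benzene
Conditions: NaH, PMBCl, Bu4NI (cat.), THF, 0 °C to rt
Reagents that add atoms: 4-methoxybenzyl chloride, COc1ccc(CCl)cc1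
Why: Williamson etherification of the primary alkoxide with a benzylic chloride; with one equivalent of base the less acidic acetylenic C–H is untouched.

Step 2
Reactants: 2 1-methoxy-4-[(prop-2-yn-1-yloxy)methyl]benzene
Product: 3 methyl 4-[(4-methoxybenzyl)oxy]but-2-ynoate
Conditions: n-BuLi, THF, −78 °C; ClCO2Me, −78 to −20 °C
Reagents that add atoms: methyl chloroformate, COC(=O)Cl
Why: Deprotonation of the terminal alkyne and C‑acylation of the lithium acetylide with a chloroformate (alkynoate synthesis); low temperature keeps the acetylide from adding to the product.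

Step 3
Reactants: 3 methyl 4-[(4-methoxybenzyl)oxy]but-2-ynoate
Product: 4 methyl (2Z)-3-{[(4-methoxybenzyl)oxy]methyl}penta-2,4-dienoate
Conditions: CH2=CHMgBr (2.2 equiv), CuI (1.1 equiv), THF, −78 °C; then 3; NH4Cl (aq) at −78 °C
Reagents that add atoms: vinylmagnesium bromide, C=C[Mg]Br
Why: syn‑Carbocupration (conjugate addition of a vinyl cuprate to an alkynoate): vinyl and copper add cis, and protonation of the alkenylcopper at −78 °C with retention leaves the ester cis to CH2OPMB and trans to the new vinyl group, the "outside" geometry a reactive diene terminus needs.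

Step 4
Reactants: 4 methyl (2Z)-3-{[(4-methoxybenzyl)oxy]methyl}penta-2,4-dienoate
Product: 5 (2Z)-3-{[(4-methoxybenzyl)oxy]methyl}penta-2,4-dien-1-ol
Conditions: iBu2AlH (2.2 equiv), CH2Cl2, −78 °C; potassium sodium tartrate (aq)
Reagents that add atoms: none
Why: 1,2‑Reduction of the conjugated ester to the allylic alcohol by iBu2AlH; the diene and its geometry are not affected.

Step 5
Reactants: 5 (2Z)-3-{[(4-methoxybenzyl)oxy]methyl}penta-2,4-dien-1-ol
Product: 6 tert-butyl{[(2Z)-3-{[(4-methoxybenzyl)oxy]methyl}penta-2,4-dien-1-yl]oxy}dimethylsilane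
Conditions: TBSCl, imidazole, CH2Cl2, 0 °C to rt
Reagents that add atoms: tert-butyldimethylsilyl chloride, CC(C)(C)[Si](C)(C)Cl
Why: Silylation of a primary allylic alcohol; the silyl ether can later be removed beside the PMB ether and makes the diene electron‑rich again.

Step 6
Reactants: 7 (2E)-4-methylpent-2-enoic acid; 8 (4R)-4-benzyl-1,3-oxazolidin-2-one
Product: 10 (4R)-4-benzyl-3-[(2E)-4-methylpent-2-enoyl]-1,3-oxazolidin-2-one, via mixed pivalic anhydride 9 (not isolated)
Conditions: t-BuCOCl, Et3N, THF, −20 °C; then 8, LiCl, −20 °C to rt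
Reagents that add atoms: none
Why: N‑Acylation of the oxazolidinone by the mixed anhydride under LiCl/Et3N activation; attack occurs at the less hindered enoyl carbonyl and the mild base leaves the (E)‑alkene in place.

Step 7
Reactants: 6 tert-butyl{[(2Z)-3-{[(4-methoxybenzyl)oxy]methyl}penta-2,4-dien-1-yl]oxy}dimethylsilane; 10 (4R)-4-benzyl-3-[(2E)-4-methylpent-2-enoyl]-1,3-oxazolidin-2-one
Product: 11 (4R)-4-benzyl-3-{[(1S,2S,6S)-2-{[(tert-butyldimethylsilyl)oxy]methyl}-3-{[(4-methoxybenzyl)oxy]methyl}-6-(propan-2-yl)cyclohex-3-en-1-yl]carbonyl}-1,3-oxazolidin-2-one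
Conditions: Et2AlCl (1.4 equiv), CH2Cl2, −40 to −10 °C
Reagents that add atoms: none
Why: Auxiliary‑controlled Diels–Alder reaction of the Et2AlCl‑chelated s‑cis imide: endo addition on the face away from the benzyl group makes the acyl group (C‑6) and the CH2OTBS group (C‑5) cis, and the (E)‑dienophile puts isopropyl (C‑1) trans to the acyl group. The hindered β‑carbon should bond to the unsubstituted diene terminus, the 1‑substituent outweighing the 2‑substituent, which gives the required regiochemistry.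

Step 8
Reactants: 11 (4R)-4-benzyl-3-{[(1S,2S,6S)-2-{[(tert-butyldimethylsilyl)oxy]methyl}-3-{[(4-methoxybenzyl)oxy]methyl}-6-(propan-2-yl)cyclohex-3-en-1-yl]carbonyl}-1,3-oxazolidin-2-one
Product: 13 (1S,2S,6S)-2-{[(tert-butyldimethylsilyl)oxy]methyl}-3-{[(4-methoxybenzyl)oxy]methyl}-6-(propan-2-yl)cyclohex-3-ene-1-carboxylic acid, via peroxy acid 12 (not isolated)
Conditions: LiOH, H2O2, THF/H2O, 0 °C; Na2SO3 (aq); HCl (aq) to pH 3
Reagents that add atoms: hydrogen peroxide, OO
Why: Hydroperoxide cleavage of the N‑acyloxazolidinone: LiOOH attacks the exocyclic carbonyl selectively and sulfite reduces the peroxy acid; the conditions are too weakly basic to epimerise C‑6.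

Step 9
Reactants: 13 (1S,2S,6S)-2-{[(tert-butyldimethylsilyl)oxy]methyl}-3-{[(4-methoxybenzyl)oxy]methyl}-6-(propan-2-yl)cyclohex-3-ene-1-carboxylic acid
Product: 14 (1S,2S,4S,5R,8R)-8-{[(tert-butyldimethylsilyl)oxy]methyl}-4-iodo-5-{[(4-methoxybenzyl)oxy]methyl}-2-(propan-2-yl)-6-oxabicyclo[3.2.1]octan-7-one
Conditions: I2, KI, NaHCO3, THF/H2O, 0 °C, dark
Reagents that add atoms: iodine, II
Why: Kinetic iodolactonisation: the carboxylate opens the iodonium ion at the tertiary alkene carbon C‑4 to give the γ‑lactone, so the new C‑4–O bond is necessarily cis to the C‑6 carboxyl carbon and the quaternary stereocentre is set intramolecularly; iodine ends trans on C‑3.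

Step 10
Reactants: 14 (1S,2S,4S,5R,8R)-8-{[(tert-butyldimethylsilyl)oxy]methyl}-4-iodo-5-{[(4-methoxybenzyl)oxy]methyl}-2-(propan-2-yl)-6-oxabicyclo[3.2.1]octan-7-one
Product: 15 (1S,2S,5R,8R)-8-{[(tert-butyldimethylsilyl)oxy]methyl}-5-{[(4-methoxybenzyl)oxy]methyl}-2-(propan-2-yl)-6-oxabicyclo[3.2.1]octan-7-one
Conditions: Bu3SnH, AIBN (cat.), toluene, 80 °C
Reagents that add atoms: none
Why: Radical chain reduction of the secondary iodide; removing iodine now prevents epoxide formation from the C‑4 alkoxide in step 12.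

Step 11
Reactants: 15 (1S,2S,5R,8R)-8-{[(tert-butyldimethylsilyl)oxy]methyl}-5-{[(4-methoxybenzyl)oxy]methyl}-2-(propan-2-yl)-6-oxabicyclo[3.2.1]octan-7-one
Product: 16 (1S,2S,5R,8R)-8-{[(tert-butyldimethylsilyl)oxy]methyl}-5-{[(4-methoxybenzyl)oxy]methyl}-2-(propan-2-yl)-6-oxabicyclo[3.2.1]octan-7-ol (both C‑7 epimers)
Conditions: iBu2AlH (1.2 equiv), CH2Cl2, −78 °C; potassium sodium tartrate (aq)
Reagents that add atoms: none
Why: Half‑reduction of the bridged γ‑lactone to the lactol; the tetrahedral aluminate is stable at −78 °C until work‑up.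

Step 12
Reactants: 16 (1S,2S,5R,8R)-8-{[(tert-butyldimethylsilyl)oxy]methyl}-5-{[(4-methoxybenzyl)oxy]methyl}-2-(propan-2-yl)-6-oxabicyclo[3.2.1]octan-7-ol
Product: 18 (1R,2R,3S,4S)-2-{[(tert-butyldimethylsilyl)oxy]methyl}-3-ethenyl-1-{[(4-methoxybenzyl)oxy]methyl}-4-(propan-2-yl)cyclohexan-1-ol, via open hydroxy aldehyde 17 (not isolated)
Conditions: Ph3PCH3Br, KOtBu, THF, 0 to 40 °C
Reagents that add atoms: methyltriphenylphosphonium bromide, C[P+](c1ccccc1)(c1ccccc1)c1ccccc1.[Br-]
Why: Wittig methylenation of a lactol through its open hydroxy‑aldehyde form: the aldehyde carbon becomes the C‑6 vinyl group and the C‑4 tertiary hydroxyl is released; the C‑6 substituent is equatorial, so there is no driving force for epimerisation.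

Step 13
Reactants: 18 (1R,2R,3S,4S)-2-{[(tert-butyldimethylsilyl)oxy]methyl}-3-ethenyl-1-{[(4-methoxybenzyl)oxy]methyl}-4-(propan-2-yl)cyclohexan-1-ol
Product: 19 (1R,2R,3S,4S)-3-ethenyl-2-(hydroxymethyl)-1-{[(4-methoxybenzyl)oxy]methyl}-4-(propan-2-yl)cyclohexan-1-ol
Conditions: Bu4NF, THF, 0 °C to rt
Reagents that add atoms: none
Why: Fluoride cleavage of the primary silyl ether; the PMB ether, the vinyl group and the tertiary alcohol are inert.

Step 14
Reactants: 19 (1R,2R,3S,4S)-3-ethenyl-2-(hydroxymethyl)-1-{[(4-methoxybenzyl)oxy]methyl}-4-(propan-2-yl)cyclohexan-1-ol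
Product: 21 (1S,2R,5S,6S)-6-ethenyl-2-hydroxy-2-{[(4-methoxybenzyl)oxy]methyl}-5-(propan-2-yl)cyclohexane-1-carboxylic acid, via hydroxy aldehyde 20 (not isolated)
Conditions: TEMPO (cat.), PhI(OAc)2 (2.2 equiv), MeCN/H2O (1:1), rt
Reagents that add atoms: water, O
Why: Oxoammonium (TEMPO/PhI(OAc)2) oxidation of the primary alcohol through the aldehyde hydrate to the acid; the tertiary alcohol cannot be oxidised and the near‑neutral medium avoids retro‑aldol cleavage and C‑5 epimerisation of the β‑hydroxy aldehyde.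

Step 15
Reactants: 21 (1S,2R,5S,6S)-6-ethenyl-2-hydroxy-2-{[(4-methoxybenzyl)oxy]methyl}-5-(propan-2-yl)cyclohexane-1-carboxylic acid; 22 tert-butyl 2-(bromomethyl)prop-2-enoate
Product: 23 tert-butyl 2-[({[(1S,2R,5S,6S)-6-ethenyl-2-hydroxy-2-{[(4-methoxybenzyl)oxy]methyl}-5-(propan-2-yl)cyclohexyl]carbonyl}oxy)methyl]prop-2-enoate
Conditions: KHCO3, DMF, 0 °C to rt
Reagents that add atoms: none
Why: O‑Alkylation of the carboxylate with an activated allylic bromide (SN2 or SN2' give the same ester); bicarbonate deprotonates neither the tertiary alcohol nor C‑5.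

Step 16
Reactants: 23 tert-butyl 2-[({[(1S,2R,5S,6S)-6-ethenyl-2-hydroxy-2-{[(4-methoxybenzyl)oxy]methyl}-5-(propan-2-yl)cyclohexyl]carbonyl}oxy)methyl]prop-2-enoate
Product: 24 tert-butyl (5aR,6S,9R,9aS)-9-hydroxy-9-{[(4-methoxybenzyl)oxy]methyl}-1-oxo-6-(propan-2-yl)-1,3,5a,6,7,8,9,9a-octahydro-2-benzoxepine-4-carboxylate
Conditions: second-generation Hoveyda–Grubbs catalyst RuCl2(H2IMes)(=CH-C6H4-2-OiPr) (10 mol % in portions), toluene (0.002 M), 80 °C, argon sparge
Reagents that add atoms: none
Why: Ring‑closing olefin metathesis. The ruthenium alkylidene initiates on the monosubstituted C‑6 vinyl group, and the resulting ring A‑bound alkylidene adds intramolecularly to the C=CH2 of the acrylate to form a ruthenacyclobutane; cycloreversion gives the trisubstituted enoate and [Ru]=CH2, which leaves as ethene. The closest known reaction type is the ring‑closing metathesis of acrylate‑ and methacrylate‑type dienes to unsaturated lactones. Ring B closes as a seven‑membered ring in which both carbons of the new C=C are ring members, so the alkene geometry is fixed by the ring. No stereocentre is formed, and the neutral medium leaves the epimerisable C‑5 and the β‑hydroxy ester alone. The selectivity needed is ring closure over intermolecular cross‑metathesis: the cis (axial/equatorial, gauche) placement of the C‑5 ester arm and the C‑6 vinyl group on the ring A chair, high dilution and removal of ethene secure it. A phosphine‑free catalyst is chosen because PCy3 would add to the acrylate unit; the free tertiary hydroxyl and the PMB ether are tolerated.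

Step 17
Reactants: 24 tert-butyl (5aR,6S,9R,9aS)-9-hydroxy-9-{[(4-methoxybenzyl)oxy]methyl}-1-oxo-6-(propan-2-yl)-1,3,5a,6,7,8,9,9a-octahydro-2-benzoxepine-4-carboxylate
Product: 25 tert-butyl (5aR,6S,9R,9aS)-9-hydroxy-9-(hydroxymethyl)-1-oxo-6-(propan-2-yl)-1,3,5a,6,7,8,9,9a-octahydro-2-benzoxepine-4-carboxylate
Conditions: DDQ, CH2Cl2/pH 7 phosphate buffer (10:1), 0 °C
Reagents that add atoms: none
Why: Oxidative PMB cleavage: DDQ oxidises the electron‑rich benzyl ether to an oxocarbenium ion that water hydrolyses; the wet buffered medium favours hydrolysis over capture by the neighbouring tertiary hydroxyl, and 25 is acylated at once because its free CH2OH could slowly translactonise.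

Step 18
Reactants: 26 2,3-dibromoprop-1-ene; 27 (4-methoxyphenyl)methanol
Product: 28 1-{[(2-bromoprop-2-en-1-yl)oxy]methyl}-4-methoxybenzene
Conditions: NaH, THF, 0 °C to rt
Reagents that add atoms: none
Why: Williamson etherification at the allylic bromide; the vinylic bromide does not react with alkoxide.

Step 19
Reactants: 28 1-{[(2-bromoprop-2-en-1-yl)oxy]methyl}-4-methoxybenzene; 29 tert-butyldimethyl{[(2E)-3-(4,4,5,5-tetramethyl-1,3,2-dioxaborolan-2-yl)prop-2-en-1-yl]oxy}silane
Product: 30 tert-butyl{[(2E)-4-{[(4-methoxybenzyl)oxy]methyl}penta-2,4-dien-1-yl]oxy}dimethylsilane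
Conditions: Pd(PPh3)4 (5 mol %), K3PO4, THF/H2O, 60 °C
Reagents that add atoms: none
Why: Suzuki–Miyaura coupling of a vinyl bromide with an (E)‑alkenylboronate under zerovalent palladium catalysis; the alkene geometry is retained, which gives the (E)‑1,3‑disubstituted diene.

Step 20
Reactants: 31 (4S)-4-benzyl-1,3-oxazolidin-2-one
Product: 32 (4S)-4-benzyl-3-(prop-2-enoyl)-1,3-oxazolidin-2-one
Conditions: MeMgBr, THF, −78 °C; acryloyl chloride, −78 to 0 °C
Reagents that add atoms: acryloyl chloride, C=CC(=O)Cl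
Why: N‑Acylation of the bromomagnesium salt of the oxazolidinone at low temperature, conditions that avoid polymerisation of the acryloyl imide.

Step 21
Reactants: 30 tert-butyl{[(2E)-4-{[(4-methoxybenzyl)oxy]methyl}penta-2,4-dien-1-yl]oxy}dimethylsilane; 32 (4S)-4-benzyl-3-(prop-2-enoyl)-1,3-oxazolidin-2-one
Product: 33 (4S)-4-benzyl-3-{[(1R,2S)-2-{[(tert-butyldimethylsilyl)oxy]methyl}-4-{[(4-methoxybenzyl)oxy]methyl}cyclohex-3-en-1-yl]carbonyl}-1,3-oxazolidin-2-one
Conditions: Et2AlCl (1.4 equiv), CH2Cl2, −78 to −40 °C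
Reagents that add atoms: none
Why: Auxiliary‑controlled Diels–Alder reaction: the 1‑substituent (ortho) and the 3‑substituent (para) of the diene direct the same regiochemistry, and endo addition to the chelated imide on the face away from the benzyl group sets C‑1' and C‑6' cis and in the absolute sense of the target.

Step 22
Reactants: 33 (4S)-4-benzyl-3-{[(1R,2S)-2-{[(tert-butyldimethylsilyl)oxy]methyl}-4-{[(4-methoxybenzyl)oxy]methyl}cyclohex-3-en-1-yl]carbonyl}-1,3-oxazolidin-2-one
Product: 35 (1R,2S)-2-{[(tert-butyldimethylsilyl)oxy]methyl}-4-{[(4-methoxybenzyl)oxy]methyl}cyclohex-3-ene-1-carboxylic acid, via peroxy acid 34 (not isolated)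
Conditions: LiOH, H2O2, THF/H2O, 0 °C; Na2SO3 (aq); HCl (aq) to pH 3
Reagents that add atoms: hydrogen peroxide, OO
Why: Hydroperoxide cleavage of the N‑acyloxazolidinone as in step 8; C‑6', α to the carbonyl, is not epimerised under these conditions.

Step 23
Reactants: 35 (1R,2S)-2-{[(tert-butyldimethylsilyl)oxy]methyl}-4-{[(4-methoxybenzyl)oxy]methyl}cyclohex-3-ene-1-carboxylic acid
Product: 36 1-[(1R,2S)-2-{[(tert-butyldimethylsilyl)oxy]methyl}-4-{[(4-methoxybenzyl)oxy]methyl}cyclohex-3-en-1-yl]ethan-1-one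
Conditions: MeLi (2.3 equiv), Et2O, 0 °C; poured into cold NH4Cl (aq)
Reagents that add atoms: methyllithium, [Li]C
Why: Ketone synthesis from a carboxylic acid and MeLi: the second equivalent adds to the lithium carboxylate to give a gem‑diolate that collapses to the ketone only on work‑up, so neither over‑addition nor base‑mediated epimerisation of C‑6' should occur.

Step 24
Reactants: 36 1-[(1R,2S)-2-{[(tert-butyldimethylsilyl)oxy]methyl}-4-{[(4-methoxybenzyl)oxy]methyl}cyclohex-3-en-1-yl]ethan-1-one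
Product: 37 tert-butyl{[(1S,6R)-3-{[(4-methoxybenzyl)oxy]methyl}-6-(prop-1-en-2-yl)cyclohex-2-en-1-yl]methoxy}dimethylsilane
Conditions: Cp2TiMe2, toluene, 65 °C, dark
Reagents that add atoms: dimethyltitanocene, [CH3-].[CH3-].[Ti+4].c1cc[cH-]c1.c1cc[cH-]c1
Why: Non‑basic carbonyl methylenation (Petasis olefination through Cp2Ti=CH2); chosen over a Wittig reagent because the cis α‑stereocentre of the ketone could epimerise with a basic ylide.

Step 25
Reactants: 37 tert-butyl{[(1S,6R)-3-{[(4-methoxybenzyl)oxy]methyl}-6-(prop-1-en-2-yl)cyclohex-2-en-1-yl]methoxy}dimethylsilane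
Product: 38 tert-butyl{[(1R,6S)-3-{[(4-methoxybenzyl)oxy]methyl}-6-(propan-2-yl)cyclohex-2-en-1-yl]methoxy}dimethylsilane
Conditions: H2 (1 atm), RhCl(PPh3)3 (5 mol %), benzene/EtOH, rt
Reagents that add atoms: none
Why: Homogeneous hydrogenation with RhCl(PPh3)3 reduces the 1,1‑disubstituted alkene much faster than the trisubstituted ring alkene and does not hydrogenolyse the PMB ether; no stereocentre is created.

Step 26
Reactants: 38 tert-butyl{[(1R,6S)-3-{[(4-methoxybenzyl)oxy]methyl}-6-(propan-2-yl)cyclohex-2-en-1-yl]methoxy}dimethylsilane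
Product: 39 [(1R,6S)-3-{[(4-methoxybenzyl)oxy]methyl}-6-(propan-2-yl)cyclohex-2-en-1-yl]methanol
Conditions: Bu4NF, THF, 0 °C to rt
Reagents that add atoms: none
Why: Fluoride cleavage of the primary silyl ether; the PMB ether stays.

Step 27
Reactants: 39 [(1R,6S)-3-{[(4-methoxybenzyl)oxy]methyl}-6-(propan-2-yl)cyclohex-2-en-1-yl]methanol
Product: 40 (1R,6S)-3-{[(4-methoxybenzyl)oxy]methyl}-6-(propan-2-yl)cyclohex-2-ene-1-carbaldehyde
Conditions: Dess–Martin periodinane, NaHCO3, CH2Cl2, 0 °C
Reagents that add atoms: none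
Why: Dess–Martin oxidation under buffered, non‑basic conditions should give the β,γ‑unsaturated aldehyde without epimerisation at C‑1' or conjugation; it is used at once.

Step 28
Reactants: 40 (1R,6S)-3-{[(4-methoxybenzyl)oxy]methyl}-6-(propan-2-yl)cyclohex-2-ene-1-carbaldehyde; 41 ethyl 2-(diethoxyphosphoryl)prop-2-enoate; 27 (4-methoxyphenyl)methanol
Product: 43 ethyl (2E)-2-{[(4-methoxybenzyl)oxy]methyl}-3-[(1R,6S)-3-{[(4-methoxybenzyl)oxy]methyl}-6-(propan-2-yl)cyclohex-2-en-1-yl]prop-2-enoate, via sodium phosphonate 42 (not isolated)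
Conditions: 27, NaH, THF, 0 °C; 41, 0 °C; then 40, −40 °C to rt
Reagents that add atoms: none
Why: Tandem oxa‑Michael/Horner–Wadsworth–Emmons reaction: the alkoxide adds to the vinylphosphonate to give the stabilised phosphonate anion, which olefinates the aldehyde. As with other α‑substituted phosphonoacetates and α‑branched aldehydes the (E)‑enoate (ring trans to ester) should predominate, and the weakly basic anion should add to the aldehyde faster than it enolises it.

Step 29
Reactants: 43 ethyl (2E)-2-{[(4-methoxybenzyl)oxy]methyl}-3-[(1R,6S)-3-{[(4-methoxybenzyl)oxy]methyl}-6-(propan-2-yl)cyclohex-2-en-1-yl]prop-2-enoate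
Product: 44 (2E)-2-{[(4-methoxybenzyl)oxy]methyl}-3-[(1R,6S)-3-{[(4-methoxybenzyl)oxy]methyl}-6-(propan-2-yl)cyclohex-2-en-1-yl]prop-2-enoic acid
Conditions: LiOH, THF/MeOH/H2O, 40 °C; HCl (aq) to pH 4
Reagents that add atoms: lithium hydroxide, [Li+].[OH-]
Why: Saponification of the ethyl ester; PMB ethers are stable to base and C‑1', γ to the carboxylate, is not deprotonated by hydroxide.

Step 30
Reactants: 25 tert-butyl (5aR,6S,9R,9aS)-9-hydroxy-9-(hydroxymethyl)-1-oxo-6-(propan-2-yl)-1,3,5a,6,7,8,9,9a-octahydro-2-benzoxepine-4-carboxylate; 44 (2E)-2-{[(4-methoxybenzyl)oxy]methyl}-3-[(1R,6S)-3-{[(4-methoxybenzyl)oxy]methyl}-6-(propan-2-yl)cyclohex-2-en-1-yl]prop-2-enoic acid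
Product: 46 tert-butyl (5aR,6S,9R,9aS)-9-hydroxy-9-({[(2E)-2-{[(4-methoxybenzyl)oxy]methyl}-3-[(1R,6S)-3-{[(4-methoxybenzyl)oxy]methyl}-6-(propan-2-yl)cyclohex-2-en-1-yl]prop-2-enoyl]oxy}methyl)-1-oxo-6-(propan-2-yl)-1,3,5a,6,7,8,9,9a-octahydro-2-benzoxepine-4-carboxylate, via mixed trichlorobenzoic anhydride 45 (not isolated)
Conditions: 2,4,6-Cl3C6H2COCl, Et3N, THF, rt; then 25, DMAP, toluene, rt
Reagents that add atoms: none
Why: Yamaguchi esterification through the mixed anhydride; only the primary hydroxyl of the 1,2‑diol is acylated, the tertiary one being far too hindered, and the trisubstituted enoate of ring B is too hindered for attack by DMAP.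

Step 31
Reactants: 46 tert-butyl (5aR,6S,9R,9aS)-9-hydroxy-9-({[(2E)-2-{[(4-methoxybenzyl)oxy]methyl}-3-[(1R,6S)-3-{[(4-methoxybenzyl)oxy]methyl}-6-(propan-2-yl)cyclohex-2-en-1-yl]prop-2-enoyl]oxy}methyl)-1-oxo-6-(propan-2-yl)-1,3,5a,6,7,8,9,9a-octahydro-2-benzoxepine-4-carboxylate
Product: 47 (5aR,6S,9R,9aS)-9-hydroxy-9-({[(2E)-2-(hydroxymethyl)-3-[(1R,6S)-3-(hydroxymethyl)-6-(propan-2-yl)cyclohex-2-en-1-yl]prop-2-enoyl]oxy}methyl)-1-oxo-6-(propan-2-yl)-1,3,5a,6,7,8,9,9a-octahydro-2-benzoxepine-4-carboxylic acid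
Conditions: CF3CO2H/CH2Cl2 (1:4), anisole, 0 °C; NaHCO3 (aq) wash, then pH 3
Reagents that add atoms: none
Why: Acidolysis: the tert‑butyl ester loses isobutene and both PMB ethers lose the 4‑methoxybenzyl cation, which anisole traps by Friedel–Crafts alkylation; the tertiary carbinol is flanked by electron‑poor carbons and should resist ionisation, and the mild bicarbonate wash cleaves any trifluoroacetate esters.

## Compound list

1 | prop-2-yn-1-ol | C#CCO | starting material
2 | 1-methoxy-4-[(prop-2-yn-1-yloxy)methyl]benzene | C#CCOCc1ccc(OC)cc1 | intermediate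
3 | methyl 4-[(4-methoxybenzyl)oxy]but-2-ynoate | COC(=O)C#CCOCc1ccc(OC)cc1 | intermediate
4 | methyl (2Z)-3-{[(4-methoxybenzyl)oxy]methyl}penta-2,4-dienoate | COC(=O)/C=C(/C=C)COCc1ccc(OC)cc1 | intermediate
5 | (2Z)-3-{[(4-methoxybenzyl)oxy]methyl}penta-2,4-dien-1-ol | OC/C=C(/C=C)COCc1ccc(OC)cc1 | intermediate
6 | tert-butyl{[(2Z)-3-{[(4-methoxybenzyl)oxy]methyl}penta-2,4-dien-1-yl]oxy}dimethylsilane | CC(C)(C)[Si](C)(C)OC/C=C(/C=C)COCc1ccc(OC)cc1 | intermediate
7 | (2E)-4-methylpent-2-enoic acid | CC(C)/C=C/C(=O)O | starting material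
8 | (4R)-4-benzyl-1,3-oxazolidin-2-one | O=C1N[C@H](Cc2ccccc2)CO1 | starting material
9 | (2E)-4-methylpent-2-enoic pivalic anhydride | CC(C)/C=C/C(=O)OC(=O)C(C)(C)C | intermediate (not isolated)
10 | (4R)-4-benzyl-3-[(2E)-4-methylpent-2-enoyl]-1,3-oxazolidin-2-one | CC(C)/C=C/C(=O)N1C(=O)OC[C@H]1Cc1ccccc1 | intermediate
11 | (4R)-4-benzyl-3-{[(1S,2S,6S)-2-{[(tert-butyldimethylsilyl)oxy]methyl}-3-{[(4-methoxybenzyl)oxy]methyl}-6-(propan-2-yl)cyclohex-3-en-1-yl]carbonyl}-1,3-oxazolidin-2-one | CC(C)[C@@H]1CC=C(COCc2ccc(OC)cc2)[C@@H](CO[Si](C)(C)C(C)(C)C)[C@H]1C(=O)N3C(=O)OC[C@H]3Cc4ccccc4 | intermediate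
12 | (1S,2S,6S)-2-{[(tert-butyldimethylsilyl)oxy]methyl}-3-{[(4-methoxybenzyl)oxy]methyl}-6-(propan-2-yl)cyclohex-3-ene-1-carboperoxoic acid | CC(C)[C@@H]1CC=C(COCc2ccc(OC)cc2)[C@@H](CO[Si](C)(C)C(C)(C)C)[C@H]1C(=O)OO | intermediate (not isolated)
13 | (1S,2S,6S)-2-{[(tert-butyldimethylsilyl)oxy]methyl}-3-{[(4-methoxybenzyl)oxy]methyl}-6-(propan-2-yl)cyclohex-3-ene-1-carboxylic acid | CC(C)[C@@H]1CC=C(COCc2ccc(OC)cc2)[C@@H](CO[Si](C)(C)C(C)(C)C)[C@H]1C(=O)O | intermediate
14 | (1S,2S,4S,5R,8R)-8-{[(tert-butyldimethylsilyl)oxy]methyl}-4-iodo-5-{[(4-methoxybenzyl)oxy]methyl}-2-(propan-2-yl)-6-oxabicyclo[3.2.1]octan-7-one | CC(C)[C@@H]1C[C@H](I)[C@@]2(COCc3ccc(OC)cc3)OC(=O)[C@@H]1[C@@H]2CO[Si](C)(C)C(C)(C)C | intermediate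
15 | (1S,2S,5R,8R)-8-{[(tert-butyldimethylsilyl)oxy]methyl}-5-{[(4-methoxybenzyl)oxy]methyl}-2-(propan-2-yl)-6-oxabicyclo[3.2.1]octan-7-one | CC(C)[C@@H]1CC[C@@]2(COCc3ccc(OC)cc3)OC(=O)[C@@H]1[C@@H]2CO[Si](C)(C)C(C)(C)C | intermediate
16 | (1S,2S,5R,8R)-8-{[(tert-butyldimethylsilyl)oxy]methyl}-5-{[(4-methoxybenzyl)oxy]methyl}-2-(propan-2-yl)-6-oxabicyclo[3.2.1]octan-7-ol (both C-7 epimers) | CC(C)[C@@H]1CC[C@@]2(COCc3ccc(OC)cc3)OC(O)[C@@H]1[C@@H]2CO[Si](C)(C)C(C)(C)C | intermediate
17 | (1S,2R,3R,6S)-2-{[(tert-butyldimethylsilyl)oxy]methyl}-3-hydroxy-3-{[(4-methoxybenzyl)oxy]methyl}-6-(propan-2-yl)cyclohexane-1-carbaldehyde | CC(C)[C@@H]1CC[C@](O)(COCc2ccc(OC)cc2)[C@@H](CO[Si](C)(C)C(C)(C)C)[C@H]1C=O | intermediate (not isolated)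
18 | (1R,2R,3S,4S)-2-{[(tert-butyldimethylsilyl)oxy]methyl}-3-ethenyl-1-{[(4-methoxybenzyl)oxy]methyl}-4-(propan-2-yl)cyclohexan-1-ol | CC(C)[C@@H]1CC[C@](O)(COCc2ccc(OC)cc2)[C@@H](CO[Si](C)(C)C(C)(C)C)[C@H]1C=C | intermediate
19 | (1R,2R,3S,4S)-3-ethenyl-2-(hydroxymethyl)-1-{[(4-methoxybenzyl)oxy]methyl}-4-(propan-2-yl)cyclohexan-1-ol | CC(C)[C@@H]1CC[C@](O)(COCc2ccc(OC)cc2)[C@@H](CO)[C@H]1C=C | intermediate
20 | (1S,2R,5S,6S)-6-ethenyl-2-hydroxy-2-{[(4-methoxybenzyl)oxy]methyl}-5-(propan-2-yl)cyclohexane-1-carbaldehyde | CC(C)[C@@H]1CC[C@](O)(COCc2ccc(OC)cc2)[C@@H](C=O)[C@H]1C=C | intermediate (not isolated)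
21 | (1S,2R,5S,6S)-6-ethenyl-2-hydroxy-2-{[(4-methoxybenzyl)oxy]methyl}-5-(propan-2-yl)cyclohexane-1-carboxylic acid | CC(C)[C@@H]1CC[C@](O)(COCc2ccc(OC)cc2)[C@@H](C(=O)O)[C@H]1C=C | intermediate
22 | tert-butyl 2-(bromomethyl)prop-2-enoate | C=C(CBr)C(=O)OC(C)(C)C | starting material
23 | tert-butyl 2-[({[(1S,2R,5S,6S)-6-ethenyl-2-hydroxy-2-{[(4-methoxybenzyl)oxy]methyl}-5-(propan-2-yl)cyclohexyl]carbonyl}oxy)methyl]prop-2-enoate | CC(C)[C@@H]1CC[C@](O)(COCc2ccc(OC)cc2)[C@@H](C(=O)OCC(=C)C(=O)OC(C)(C)C)[C@H]1C=C | intermediate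
24 | tert-butyl (5aR,6S,9R,9aS)-9-hydroxy-9-{[(4-methoxybenzyl)oxy]methyl}-1-oxo-6-(propan-2-yl)-1,3,5a,6,7,8,9,9a-octahydro-2-benzoxepine-4-carboxylate | CC(C)[C@@H]1CC[C@](O)(COCc3ccc(OC)cc3)[C@H]2C(=O)OCC(C(=O)OC(C)(C)C)=C[C@@H]12 | intermediate
25 | tert-butyl (5aR,6S,9R,9aS)-9-hydroxy-9-(hydroxymethyl)-1-oxo-6-(propan-2-yl)-1,3,5a,6,7,8,9,9a-octahydro-2-benzoxepine-4-carboxylate | CC(C)[C@@H]1CC[C@](O)(CO)[C@H]2C(=O)OCC(C(=O)OC(C)(C)C)=C[C@@H]12 | intermediate
26 | 2,3-dibromoprop-1-ene | C=C(Br)CBr | starting material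
27 | (4-methoxyphenyl)methanol | COc1ccc(CO)cc1 | starting material
28 | 1-{[(2-bromoprop-2-en-1-yl)oxy]methyl}-4-methoxybenzene | C=C(Br)COCc1ccc(OC)cc1 | intermediate
29 | tert-butyldimethyl{[(2E)-3-(4,4,5,5-tetramethyl-1,3,2-dioxaborolan-2-yl)prop-2-en-1-yl]oxy}silane | CC(C)(C)[Si](C)(C)OC/C=C/B1OC(C)(C)C(C)(C)O1 | starting material
30 | tert-butyl{[(2E)-4-{[(4-methoxybenzyl)oxy]methyl}penta-2,4-dien-1-yl]oxy}dimethylsilane | C=C(COCc1ccc(OC)cc1)/C=C/CO[Si](C)(C)C(C)(C)C | intermediate
31 | (4S)-4-benzyl-1,3-oxazolidin-2-one | O=C1N[C@@H](Cc2ccccc2)CO1 | starting material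
32 | (4S)-4-benzyl-3-(prop-2-enoyl)-1,3-oxazolidin-2-one | C=CC(=O)N1C(=O)OC[C@@H]1Cc1ccccc1 | intermediate
33 | (4S)-4-benzyl-3-{[(1R,2S)-2-{[(tert-butyldimethylsilyl)oxy]methyl}-4-{[(4-methoxybenzyl)oxy]methyl}cyclohex-3-en-1-yl]carbonyl}-1,3-oxazolidin-2-one | CC(C)(C)[Si](C)(C)OC[C@H]1C=C(COCc2ccc(OC)cc2)CC[C@H]1C(=O)N3C(=O)OC[C@@H]3Cc4ccccc4 | intermediate
34 | (1R,2S)-2-{[(tert-butyldimethylsilyl)oxy]methyl}-4-{[(4-methoxybenzyl)oxy]methyl}cyclohex-3-ene-1-carboperoxoic acid | CC(C)(C)[Si](C)(C)OC[C@H]1C=C(COCc2ccc(OC)cc2)CC[C@H]1C(=O)OO | intermediate (not isolated)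
35 | (1R,2S)-2-{[(tert-butyldimethylsilyl)oxy]methyl}-4-{[(4-methoxybenzyl)oxy]methyl}cyclohex-3-ene-1-carboxylic acid | CC(C)(C)[Si](C)(C)OC[C@H]1C=C(COCc2ccc(OC)cc2)CC[C@H]1C(=O)O | intermediate
36 | 1-[(1R,2S)-2-{[(tert-butyldimethylsilyl)oxy]methyl}-4-{[(4-methoxybenzyl)oxy]methyl}cyclohex-3-en-1-yl]ethan-1-one | CC(C)(C)[Si](C)(C)OC[C@H]1C=C(COCc2ccc(OC)cc2)CC[C@H]1C(C)=O | intermediate
37 | tert-butyl{[(1S,6R)-3-{[(4-methoxybenzyl)oxy]methyl}-6-(prop-1-en-2-yl)cyclohex-2-en-1-yl]methoxy}dimethylsilane | CC(C)(C)[Si](C)(C)OC[C@H]1C=C(COCc2ccc(OC)cc2)CC[C@H]1C(C)=C | intermediate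
38 | tert-butyl{[(1R,6S)-3-{[(4-methoxybenzyl)oxy]methyl}-6-(propan-2-yl)cyclohex-2-en-1-yl]methoxy}dimethylsilane | CC(C)(C)[Si](C)(C)OC[C@H]1C=C(COCc2ccc(OC)cc2)CC[C@H]1C(C)C | intermediate
39 | [(1R,6S)-3-{[(4-methoxybenzyl)oxy]methyl}-6-(propan-2-yl)cyclohex-2-en-1-yl]methanol | OC[C@H]1C=C(COCc2ccc(OC)cc2)CC[C@H]1C(C)C | intermediate
40 | (1R,6S)-3-{[(4-methoxybenzyl)oxy]methyl}-6-(propan-2-yl)cyclohex-2-ene-1-carbaldehyde | O=C[C@H]1C=C(COCc2ccc(OC)cc2)CC[C@H]1C(C)C | intermediate
41 | ethyl 2-(diethoxyphosphoryl)prop-2-enoate | C=C(C(=O)OCC)P(=O)(OCC)OCC | starting material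
42 | sodium salt of ethyl 2-(diethoxyphosphoryl)-3-[(4-methoxybenzyl)oxy]propanoate | CCOC(=O)[C-](COCc1ccc(OC)cc1)P(=O)(OCC)OCC.[Na+] | intermediate (not isolated)
43 | ethyl (2E)-2-{[(4-methoxybenzyl)oxy]methyl}-3-[(1R,6S)-3-{[(4-methoxybenzyl)oxy]methyl}-6-(propan-2-yl)cyclohex-2-en-1-yl]prop-2-enoate | CCOC(=O)/C(COCc1ccc(OC)cc1)=C/[C@H]1C=C(COCc2ccc(OC)cc2)CC[C@H]1C(C)C | intermediate
44 | (2E)-2-{[(4-methoxybenzyl)oxy]methyl}-3-[(1R,6S)-3-{[(4-methoxybenzyl)oxy]methyl}-6-(propan-2-yl)cyclohex-2-en-1-yl]prop-2-enoic acid | OC(=O)/C(COCc1ccc(OC)cc1)=C/[C@H]1C=C(COCc2ccc(OC)cc2)CC[C@H]1C(C)C | intermediate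
45 | mixed anhydride of 44 with 2,4,6-trichlorobenzoic acid | O=C(OC(=O)/C(COCc1ccc(OC)cc1)=C/[C@H]1C=C(COCc2ccc(OC)cc2)CC[C@H]1C(C)C)c1c(Cl)cc(Cl)cc1Cl | intermediate (not isolated)
46 | tert-butyl (5aR,6S,9R,9aS)-9-hydroxy-9-({[(2E)-2-{[(4-methoxybenzyl)oxy]methyl}-3-[(1R,6S)-3-{[(4-methoxybenzyl)oxy]methyl}-6-(propan-2-yl)cyclohex-2-en-1-yl]prop-2-enoyl]oxy}methyl)-1-oxo-6-(propan-2-yl)-1,3,5a,6,7,8,9,9a-octahydro-2-benzoxepine-4-carboxylate | CC(C)[C@@H]1CC[C@](O)(COC(=O)/C(COCc3ccc(OC)cc3)=C/[C@H]4C=C(COCc5ccc(OC)cc5)CC[C@H]4C(C)C)[C@H]2C(=O)OCC(C(=O)OC(C)(C)C)=C[C@@H]12 | intermediate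
47 | (5aR,6S,9R,9aS)-9-hydroxy-9-({[(2E)-2-(hydroxymethyl)-3-[(1R,6S)-3-(hydroxymethyl)-6-(propan-2-yl)cyclohex-2-en-1-yl]prop-2-enoyl]oxy}methyl)-1-oxo-6-(propan-2-yl)-1,3,5a,6,7,8,9,9a-octahydro-2-benzoxepine-4-carboxylic acid | CC(C)[C@@H]1CC[C@](O)(COC(=O)/C(=C/[C@H]2C=C(CO)CC[C@H]2C(C)C)CO)[C@H]2C(=O)OCC(C(=O)O)=C[C@@H]12 | target

## Step count and least certain steps

Total: 31 steps. Longest linear sequence: 18 steps (steps 1–5, 7–17, 30, 31, from prop-2-yn-1-ol). The ring C branch is 13 steps (18, 19, 21–31).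

Step 16 (key step). Most likely failure: intermolecular cross‑metathesis and oligomerisation through the vinyl groups, or stalling of the catalyst. The 1,1‑disubstituted, electron‑poor acrylate alkene engages the ruthenium alkylidene slowly, and the ester prefers a conformation that keeps the two alkenes apart. Fallback without metathesis, setting out from 16 and returning at 24:
- The lactol 16 is treated with the α‑(tert‑butoxycarbonyl)vinylalane made from tert‑butyl propiolate, iBu2AlH and N‑methylmorpholine N‑oxide, which adds to the open hydroxy aldehyde to give the Baylis–Hillman‑type diol ester F1.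
- Acetylation of the secondary hydroxyl (Ac2O, pyridine, DMAP) gives the allylic acetate F2.
- Desilylation (HF·pyridine) gives the primary alcohol F3, and TEMPO/PhI(OAc)2 oxidation gives the acetoxy acid F4.
- The carboxylate of F4 (Cs2CO3 or catalytic DABCO, MeCN, high dilution) displaces acetate in an intramolecular SN2' reaction, which forms the O–CH2 bond of ring B and moves the double bond into the ring to give 24.

Step 7. Most likely failure: erosion of regioselectivity, because the 2‑substituent of the diene directs the opposite orientation to the 1‑substituent; a second risk is Lewis‑acid‑induced ionisation of the allylic ethers with polymerisation of the diene. Fallback that removes the conflict, setting out from 10 and returning at 18: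
- 10 is combined (Et2AlCl) with the 1‑substituted diene tert‑butyl[(2E)-penta-2,4-dien-1-yloxy]dimethylsilane F5 to give the cycloadduct without the C‑4 branch F6.
- LiOOH cleavage gives the acid F7, iodolactonisation the iodolactone F8, Bu3SnH the lactone F9, iBu2AlH the lactol F10 and methylenation the vinyl secondary alcohol F11.
- Dess–Martin oxidation gives the C‑4 ketone F12.
- Addition of PMBOCH2Li (from PMBOCH2SnBu3 and n‑BuLi, with CeCl3) on the face opposite the axial C‑5 substituent gives 18.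

Step 28. Most likely failure: loss of the C‑1' configuration by enolisation or conjugation of the β,γ‑unsaturated aldehyde under the basic olefination, and incomplete (E)‑selectivity. Fallback, setting out from 40 and returning at 43:
- The α‑(ethoxycarbonyl)vinylalane from ethyl propiolate, iBu2AlH and N‑methylmorpholine N‑oxide adds to 40 under non‑basic conditions to give the Baylis–Hillman‑type alcohol F13.
- NBS/Me2S converts it with allylic transposition into the (Z)‑allylic bromide F14 (ring trans to ester).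
- Displacement of bromide by 27 (Et3N, catalytic DABCO) gives 43.

Step 31. Most likely failure: acid‑induced side reactions during the combined deprotection, namely ionisation of the allylic alcohols, alkylation of the alkenes by the 4‑methoxybenzyl cation, or dehydration or translactonisation at the tertiary carbinol. Fallback in two stages without protic acid, setting out from 46 and returning at 47:
- DDQ in wet CH2Cl2 removes both PMB ethers to give the triol tert‑butyl ester F15.
- Me3SiOSO2CF3/2,6‑lutidine cleaves the tert‑butyl ester via the silyl ester, and a mild aqueous work‑up releases 47.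

## Further compounds

F1 | step 16 | tert-butyl 2-{hydroxy[(1S,2R,3R,6S)-2-{[(tert-butyldimethylsilyl)oxy]methyl}-3-hydroxy-3-{[(4-methoxybenzyl)oxy]methyl}-6-(propan-2-yl)cyclohexyl]methyl}prop-2-enoate | CC(C)[C@@H]1CC[C@](O)(COCc2ccc(OC)cc2)[C@@H](CO[Si](C)(C)C(C)(C)C)[C@H]1C(O)C(=C)C(=O)OC(C)(C)C
F2 | step 16 | acetate of F1 at the secondary allylic hydroxyl | CC(C)[C@@H]1CC[C@](O)(COCc2ccc(OC)cc2)[C@@H](CO[Si](C)(C)C(C)(C)C)[C@H]1C(OC(C)=O)C(=C)C(=O)OC(C)(C)C
F3 | step 16 | desilylated primary alcohol from F2 | CC(C)[C@@H]1CC[C@](O)(COCc2ccc(OC)cc2)[C@@H](CO)[C@H]1C(OC(C)=O)C(=C)C(=O)OC(C)(C)C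
F4 | step 16 | (1S,2R,5S,6S)-6-{(acetyloxy)[2-(tert-butoxycarbonyl)prop-2-en-1-ylidene... 1-acetoxy-2-(tert-butoxycarbonyl)prop-2-en-1-yl}-2-hydroxy-2-{[(4-methoxybenzyl)oxy]methyl}-5-(propan-2-yl)cyclohexane-1-carboxylic acid | CC(C)[C@@H]1CC[C@](O)(COCc2ccc(OC)cc2)[C@@H](C(=O)O)[C@H]1C(OC(C)=O)C(=C)C(=O)OC(C)(C)C
F5 | step 7 | tert-butyl[(2E)-penta-2,4-dien-1-yloxy]dimethylsilane | C=C/C=C/CO[Si](C)(C)C(C)(C)C
F6 | step 7 | (4R)-4-benzyl-3-{[(1S,2R,6S)-2-{[(tert-butyldimethylsilyl)oxy]methyl}-6-(propan-2-yl)cyclohex-3-en-1-yl]carbonyl}-1,3-oxazolidin-2-one | CC(C)[C@@H]1CC=C[C@@H](CO[Si](C)(C)C(C)(C)C)[C@H]1C(=O)N3C(=O)OC[C@H]3Cc4ccccc4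
F7 | step 7 | 2-{[(tert-butyldimethylsilyl)oxy]methyl}-6-(propan-2-yl)cyclohex-3-ene-1-carboxylic acid (C-2 arm cis, isopropyl trans to carboxyl) | CC(C)[C@@H]1CC=C[C@@H](CO[Si](C)(C)C(C)(C)C)[C@H]1C(=O)O
F8 | step 7 | 8-{[(tert-butyldimethylsilyl)oxy]methyl}-4-iodo-2-(propan-2-yl)-6-oxabicyclo[3.2.1]octan-7-one | CC(C)[C@@H]1C[C@H](I)[C@H]2OC(=O)[C@@H]1[C@@H]2CO[Si](C)(C)C(C)(C)C
F9 | step 7 | 8-{[(tert-butyldimethylsilyl)oxy]methyl}-2-(propan-2-yl)-6-oxabicyclo[3.2.1]octan-7-one | CC(C)[C@@H]1CC[C@H]2OC(=O)[C@@H]1[C@@H]2CO[Si](C)(C)C(C)(C)C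
F10 | step 7 | 8-{[(tert-butyldimethylsilyl)oxy]methyl}-2-(propan-2-yl)-6-oxabicyclo[3.2.1]octan-7-ol | CC(C)[C@@H]1CC[C@H]2OC(O)[C@@H]1[C@@H]2CO[Si](C)(C)C(C)(C)C
F11 | step 7 | 2-{[(tert-butyldimethylsilyl)oxy]methyl}-3-ethenyl-4-(propan-2-yl)cyclohexan-1-ol (hydroxyl, C-2 arm and vinyl cis; isopropyl trans) | CC(C)[C@@H]1CC[C@@H](O)[C@@H](CO[Si](C)(C)C(C)(C)C)[C@H]1C=C
F12 | step 7 | 2-{[(tert-butyldimethylsilyl)oxy]methyl}-3-ethenyl-4-(propan-2-yl)cyclohexan-1-one (C-2 arm and vinyl cis; isopropyl trans) | CC(C)[C@@H]1CCC(=O)[C@@H](CO[Si](C)(C)C(C)(C)C)[C@H]1C=C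
F13 | step 28 | ethyl 2-{hydroxy[(1R,6S)-3-{[(4-methoxybenzyl)oxy]methyl}-6-(propan-2-yl)cyclohex-2-en-1-yl]methyl}prop-2-enoate | CCOC(=O)C(=C)C(O)[C@H]1C=C(COCc2ccc(OC)cc2)CC[C@H]1C(C)C
F14 | step 28 | ethyl (2Z)-2-(bromomethyl)-3-[(1R,6S)-3-{[(4-methoxybenzyl)oxy]methyl}-6-(propan-2-yl)cyclohex-2-en-1-yl]prop-2-enoate | CCOC(=O)/C(CBr)=C/[C@H]1C=C(COCc2ccc(OC)cc2)CC[C@H]1C(C)C
F15 | step 31 | tert-butyl ester of 47 | CC(C)[C@@H]1CC[C@](O)(COC(=O)/C(CO)=C/[C@H]3C=C(CO)CC[C@H]3C(C)C)[C@H]2C(=O)OCC(C(=O)OC(C)(C)C)=C[C@@H]12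
A1 | alternative 1 | tert-butyldimethyl{[(1S,4S)-4-(propan-2-yl)cyclohex-2-en-1-yl]oxy}silane (cis) | CC(C)[C@@H]1CC[C@H](O[Si](C)(C)C(C)(C)C)C=C1
A2 | alternative 1 | dichloroketene | ClC(Cl)=C=O
A3 | alternative 1 | cis-fused 5-[(tert-butyldimethylsilyl)oxy]-8,8-dichloro-2-(propan-2-yl)bicyclo[4.2.0]octan-7-one | CC(C)[C@@H]1CC[C@H](O[Si](C)(C)C(C)(C)C)[C@H]2C(=O)C(Cl)(Cl)[C@@H]12
A4 | alternative 2 | tert-butyl{[(2E)-4-{[(4-methoxybenzyl)oxy]methyl}penta-2,4-dien-1-yl]oxy}dimethylsilane | C=C(COCc1ccc(OC)cc1)/C=C/CO[Si](C)(C)C(C)(C)C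
A5 | alternative 2 | (4S)-4-benzyl-3-(prop-2-enoyl)-1,3-oxazolidin-2-one | C=CC(=O)N1C(=O)OC[C@@H]1Cc1ccccc1
A6 | alternative 2 | (4S)-4-benzyl-3-{[(1R,2S)-2-{[(tert-butyldimethylsilyl)oxy]methyl}-4-{[(4-methoxybenzyl)oxy]methyl}cyclohex-3-en-1-yl]carbonyl}-1,3-oxazolidin-2-one | CC(C)(C)[Si](C)(C)OC[C@H]1C=C(COCc2ccc(OC)cc2)CC[C@H]1C(=O)N3C(=O)OC[C@@H]3Cc4ccccc4
A7 | alternative 3 | 4-({[tert-butyl(diphenyl)silyl]oxy}methyl)-4-hydroxy-6-[(2E)-1-[(4-methoxybenzyl)oxy]-4-methylpent-2-en-3-yl]oxan-2-one (4-hydroxyl trans to the 6-alkenyl group) | O=C1C[C@@](O)(CO[Si](c2ccccc2)(c2ccccc2)C(C)(C)C)C[C@H](O1)/C(C(C)C)=C/COCc1ccc(OC)cc1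
A8 | alternative 3 | bis(trimethylsilyl) derivative of A7 (silyl ketene acetal and silyl ether) | C[Si](C)(C)OC1=C[C@@](O[Si](C)(C)C)(CO[Si](c2ccccc2)(c2ccccc2)C(C)(C)C)C[C@H](O1)/C(C(C)C)=C/COCc1ccc(OC)cc1
A9 | alternative 3 | 2-({[tert-butyl(diphenyl)silyl]oxy}methyl)-2-hydroxy-6-{[(4-methoxybenzyl)oxy]methyl}-5-(propan-2-yl)cyclohex-4-ene-1-carboxylic acid (carboxyl, C-6 arm and hydroxyl cis) | CC(C)C1=CC[C@](O)(CO[Si](c2ccccc2)(c3ccccc3)C(C)(C)C)[C@@H](C(=O)O)[C@H]1COCc4ccc(OC)cc4
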